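**Plan**

Ring numbering: C1 (bears the isopropyl group)=C2, C3–C4 epoxide (methyl on C4), C5–C7, C8 (CH2OH), C9 (ketone), C10, C11, C12 (methyl), C13 (OH), C14 (ketone, bonded to C1).
Cuts, in retrosynthetic order: C10–C11 (made as the C10=C11 olefin of a C9 enone by ring-closing metathesis, then saturated), C1=C2 (aldol addition/dehydration), C4–C5 (B-alkyl Suzuki–Miyaura coupling), C9–C10 and C14–C1 (Grignard additions), C12–C13 (crotylboration), C8–CH2OH (enolate hydroxymethylation).
Enabling feature: in the 14-membered ring, C10–C11 is a bare CH2–CH2 link without substituent or stereocentre. It lies between the C9 ketone and the methyl-bearing C12, so it can be traced back to an enone olefin whose two halves end in plain vinyl groups.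
Forward order: fragment C2–C10 (steps 1–11, epoxide ring in step 9) and fragment C11–C14 plus C1/isopropyl (steps 12–14) are joined at C1=C2 (steps 15, 16). The C9 vinyl ketone is then unmasked (steps 17, 18), the macrocycle closes (step 19), and conjugate reduction and desilylation finish the route (steps 20, 21).
Stereochemistry: C8 comes from the (R)-benzyloxazolidinone. C3/C4 come from Sharpless epoxidation with L-(+)-diethyl tartrate of a Z-olefin whose geometry is fixed by trans-hydroalumination/iodination. C12/C13 come from a (Z)-crotyldiisopinocampheylborane, and 1E from a syn-aldol/anti-elimination pair.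

Key step: step 19

Remark: the C9 carbinol centre (16–19, 31–34) and the C1/C2 centres of 31 and 32 are transient. They are carried as mixtures, are erased in steps 18 and 16, and are left open in the SMILES.

**Route**

Step 1
Reactants: 1 (R)-4-benzyl-1,3-oxazolidin-2-one; 2 pent-4-enoyl chloride
Product: 3 (R)-4-benzyl-3-(pent-4-enoyl)-1,3-oxazolidin-2-one
Conditions: n-BuLi, THF, −78 °C; then 2, −78 → 0 °C
Reagents that add atoms: none
Why: N-Acylation of a lithiated Evans oxazolidinone with an acid chloride is routine and leaves the auxiliary stereocentre untouched.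

Step 2
Reactants: 3 (R)-4-benzyl-3-(pent-4-enoyl)-1,3-oxazolidin-2-one; 4 1,3,5-trioxane
Product: 6 (R)-4-benzyl-3-[(S)-2-(hydroxymethyl)pent-4-enoyl]-1,3-oxazolidin-2-one, via titanium enolate 5 (not isolated)
Conditions: TiCl4, iPr2NEt, CH2Cl2, 0 °C; then 4, TiCl4, 0 °C
Reagents that add atoms: none
Why: Evans titanium-enolate hydroxymethylation: the benzyl group shields one face of the chelated (Z)-enolate 5, so TiCl4-activated formaldehyde from 4 enters from the other face and sets C8 as S, while the monosubstituted alkene is too weak a nucleophile for a Prins reaction.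

Step 3
Reactants: 6 (R)-4-benzyl-3-[(S)-2-(hydroxymethyl)pent-4-enoyl]-1,3-oxazolidin-2-one
Product: 7 (S)-2-(hydroxymethyl)-N-methoxy-N-methylpent-4-enamide
Conditions: Me3Al, MeNHOMe·HCl, CH2Cl2, −10 °C → rt
Reagents that add atoms: N,O-dimethylhydroxylamine hydrochloride, CNOC.Cl
Why: Weinreb transamination with the aluminium amide: the free β-hydroxyl group binds aluminium and steers attack to the exocyclic carbonyl group, auxiliary 1 is released for reuse, and C8 is not enolised.

Step 4
Reactants: 7 (S)-2-(hydroxymethyl)-N-methoxy-N-methylpent-4-enamide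
Product: 8 (S)-2-[(tert-butyldimethylsilyloxy)methyl]-N-methoxy-N-methylpent-4-enamide
Conditions: TBSCl, imidazole, CH2Cl2, 0 °C → rt
Reagents that add atoms: tert-butyldimethylsilyl chloride, CC(C)(C)[Si](C)(C)Cl
Why: Standard silylation of a primary alcohol, which blocks retro-aldol and β-elimination pathways in the later carbonyl chemistry at C9.

Step 5
Reactants: 9 but-2-yn-1-ol
Product: 11 (Z)-3-iodobut-2-en-1-ol, via cyclic alkenylalanate 10 (not isolated)
Conditions: NaAlH2(OCH2CH2OMe)2 (Red-Al), THF, 0 °C → rt; then I2, −78 → 0 °C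
Reagents that add atoms: iodine, II
Why: Hydroxyl-directed trans-hydroalumination of a propargylic alcohol puts hydride next to CH2OH and aluminium on the methyl-bearing carbon in alanate 10, and iodinolysis with retention should give only the Z-iodide, which fixes the later cis relation of C2 and C5 on the epoxide.

Step 6
Reactants: 8 (S)-2-[(tert-butyldimethylsilyloxy)methyl]-N-methoxy-N-methylpent-4-enamide; 11 (Z)-3-iodobut-2-en-1-ol
Product: 13 (2S,6Z)-2-[(tert-butyldimethylsilyloxy)methyl]-8-hydroxy-N-methoxy-N,6-dimethyloct-6-enamide, via B-alkyl-9-BBN adduct 12 (not isolated)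
Conditions: 9-BBN-H, THF, 0 °C → rt; then 11, PdCl2(dppf) (5 mol %), Ph3As, Cs2CO3, DMF/H2O, rt
Reagents that add atoms: none
Why: B-alkyl Suzuki–Miyaura coupling: 9-BBN-H adds anti-Markovnikov to the terminal alkene much faster than it attacks the amide, and oxidative addition to zerovalent palladium, transmetalation and reductive elimination all go with retention, so C4–C5 forms with the Z geometry intact and the free hydroxyl group is tolerated.

Step 7
Reactants: 13 (2S,6Z)-2-[(tert-butyldimethylsilyloxy)methyl]-8-hydroxy-N-methoxy-N,6-dimethyloct-6-enamide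
Product: 14 (2S,6Z)-2-[(tert-butyldimethylsilyloxy)methyl]-8-hydroxy-6-methyloct-6-enal
Conditions: iBu2AlH (2.5 equiv), THF, −78 °C
Reagents that add atoms: none
Why: Reduction of a Weinreb amide stops at the chelated tetrahedral aluminium adduct, which gives the aldehyde only on work-up; one equivalent of hydride is spent on the hydroxyl group, and 14 is used crude so that C8 does not epimerise.

Step 8
Reactants: 14 (2S,6Z)-2-[(tert-butyldimethylsilyloxy)methyl]-8-hydroxy-6-methyloct-6-enal; 15 vinylmagnesium bromide
Product: 16 (2Z,7S)-7-[(tert-butyldimethylsilyloxy)methyl]-3-methyldeca-2,9-diene-1,8-diol (both C9 epimers in ring numbering)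
Conditions: 15 (3 equiv), THF, −78 → −20 °C
Reagents that add atoms: none
Why: Grignard 1,2-addition forms C9–C10 and stores the vinyl ketone as its base-stable allylic alcohol; the new carbinol centre needs no control because step 18 removes it.

Step 9
Reactants: 16 (2Z,7S)-7-[(tert-butyldimethylsilyloxy)methyl]-3-methyldeca-2,9-diene-1,8-diol
Product: 17 (4S)-4-[(tert-butyldimethylsilyloxy)methyl]-7-[(2R,3S)-3-(hydroxymethyl)-2-methyloxiran-2-yl]hept-1-en-3-ol (3S,4R,8S in ring numbering)
Conditions: Ti(OiPr)4 (20 mol %), L-(+)-diethyl tartrate (24 mol %), t-BuOOH (1.2 equiv), 4 Å molecular sieves, CH2Cl2, −25 °C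
Reagents that add atoms: tert-butyl hydroperoxide, CC(C)(C)OO
Why: Sharpless asymmetric epoxidation: with L-(+)-tartrate a nerol-type Z-trisubstituted allylic alcohol gives the (2S,3R)-epoxy alcohol, here 3S,4R, and this primary trisubstituted allylic alcohol reacts far faster than the monosubstituted vinyl carbinol at C9, so limiting the peroxide keeps the C10 vinyl group intact.

Step 10
Reactants: 17 (3S,4R,8S)-epoxy diol
Product: 18 (2R,3R)-3-{(4S)-4-[(tert-butyldimethylsilyloxy)methyl]-5-hydroxyhept-6-en-1-yl}-3-methyloxirane-2-carbaldehyde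
Conditions: TEMPO (10 mol %), PhI(OAc)2, CH2Cl2, 0 °C → rt
Reagents that add atoms: none
Why: Oxoammonium (TEMPO/PhI(OAc)2) oxidation takes a primary alcohol in preference to the hindered secondary C9 alcohol, stops at the aldehyde and spares the epoxide; the descriptor at C3 changes to R only through the priority rules.

Step 11
Reactants: 18 (2R,3R)-epoxy aldehyde with free C9 hydroxyl group
Product: 19 (2R,3R)-3-{(4S)-4-[(tert-butyldimethylsilyloxy)methyl]-5-(triethylsilyloxy)hept-6-en-1-yl}-3-methyloxirane-2-carbaldehyde
Conditions: Et3SiCl, imidazole, DMAP (cat.), CH2Cl2, 0 °C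
Reagents that add atoms: chlorotriethylsilane, CC[Si](Cl)(CC)CC
Why: Mild silylation of the only free hydroxyl group gives a C9 ether that withstands the boron aldol and the elimination yet can later be removed in the presence of both TBS ethers.

Step 12
Reactants: 20 cis-but-2-ene; 21 ethyl glyoxylate
Product: 25 ethyl (2S,3R)-2-hydroxy-3-methylpent-4-enoate, via (Z)-crotylpotassium 22 (not isolated), via (Z)-crotyldiisopinocampheylborane 23 (not isolated), via borinate 24 (not isolated)
Conditions: KOt-Bu, n-BuLi, THF, −78 → −45 °C; (−)-Ipc2BOMe [from (+)-α-pinene], −78 °C; BF3·OEt2; 21 (freshly cracked), −78 °C; NaBO3·4H2O, THF/H2O, rt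
Reagents that add atoms: none
Why: Brown asymmetric crotylboration: the Z-crotylborane reacts through a closed Zimmerman–Traxler chair, so its geometry gives the 12,13-syn relation, the isopinocampheyl groups from (+)-α-pinene select the aldehyde face that gives 13S,12R, and the perborate work-up spares the ester.

Step 13
Reactants: 25 ethyl (2S,3R)-2-hydroxy-3-methylpent-4-enoate
Product: 26 ethyl (2S,3R)-2-(tert-butyldimethylsilyloxy)-3-methylpent-4-enoate
Conditions: TBSOTf, 2,6-lutidine, CH2Cl2, 0 °C
Reagents that add atoms: tert-butyldimethylsilyl triflate, CC(C)(C)[Si](C)(C)OS(=O)(=O)C(F)(F)F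
Why: Silyl triflate silylation covers the hindered secondary alcohol under weakly basic conditions that do not epimerise C13.

Step 14
Reactants: 26 ethyl (2S,3R)-2-(tert-butyldimethylsilyloxy)-3-methylpent-4-enoate; 27 isobutylmagnesium bromide
Product: 29 (5S,6R)-5-(tert-butyldimethylsilyloxy)-2,6-dimethyloct-7-en-4-one, via Weinreb amide 28 (not isolated)
Conditions: MeNHOMe·HCl, i-PrMgCl, THF, −20 °C; then 27 (3 equiv), 0 °C → rt
Reagents that add atoms: none
Why: One-flask Weinreb ketone synthesis: the magnesium amide turns the ester into 28 without touching the α-silyloxy centre, and the chelated tetrahedral adduct of 28 and 27 prevents a second addition, so C14–C1 forms cleanly.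

Step 15
Reactants: 29 (5S,6R)-5-(tert-butyldimethylsilyloxy)-2,6-dimethyloct-7-en-4-one; 19 (2R,3R)-epoxy aldehyde with C9 triethylsilyl ether
Product: 31 1,2-syn aldol adduct (open chain C11–C14–C1–C2–C10 with C2-OH; C9-OTES; C13-OTBS; C8-CH2OTBS; 3S,4R,8S,12R,13S), via boron enolate 30 (not isolated)
Conditions: 29, n-Bu2BOTf, iPr2NEt, CH2Cl2, −78 → 0 °C; then 19, −78 → −20 °C; pH 7 buffer, MeOH, H2O2, 0 °C
Reagents that add atoms: none
Why: Boron-mediated aldol addition: n-Bu2BOTf/iPr2NEt enolises the α-silyloxy ketone at the less hindered C1 methylene to the (Z)-enolate 30, which adds only to the aldehyde through a chair transition state to give the 1,2-syn adduct, and facial selectivity is irrelevant because both new centres vanish in step 16.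

Step 16
Reactants: 31 1,2-syn aldol adduct
Product: 33 (1E)-enone (C14 ketone conjugated to C1=C2; C3–C4 epoxide; C9-OTES; C13-OTBS; C8-CH2OTBS; vinyl groups at C9 and C12), via mesylate 32 (not isolated)
Conditions: MsCl, Et3N, CH2Cl2, −10 °C; then DBU, 0 °C → rt
Reagents that add atoms: none
Why: Mesylation and β-elimination: in the 1,2-syn mesylate H1 and the leaving group are antiperiplanar when C14 and C3 are anti, and an E1cB pathway avoids allylic strain in the same sense, so both mechanisms lead to the olefin with the C14 carbonyl group trans to C3 (1E).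

Step 17
Reactants: 33 (1E)-enone with C9 triethylsilyl ether
Product: 34 (1E)-enone with free C9 allylic alcohol
Conditions: HF·pyridine, pyridine, THF, 0 °C
Reagents that add atoms: none
Why: Selective fluoride desilylation: a secondary triethylsilyl ether is cleaved much faster than primary or secondary TBS ethers, and the excess pyridine keeps the medium too weakly acidic to open the epoxide.

Step 18
Reactants: 34 (1E)-enone with free C9 allylic alcohol
Product: 35 seco C9 vinyl ketone with C11 vinyl group (bis-TBS ether; 1E,3S,4R,8S,12R,13S)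
Conditions: Dess–Martin periodinane, NaHCO3, CH2Cl2, 0 °C → rt
Reagents that add atoms: none
Why: Dess–Martin oxidation of the only free alcohol unveils the vinyl ketone under buffered, non-basic conditions, so C8 is neither epimerised nor stripped of its silyloxymethyl group by β-elimination, and the C9 epimers converge.

Step 19
Reactants: 35 seco C9 vinyl ketone with C11 vinyl group
Product: 36 macrocyclic (1E,10E)-dienedione bis-TBS ether (14-membered ring; 3S,4R,8S,12R,13S)
Conditions: RuCl2(H2IMes)(=CH–C6H4–2-OiPr) (second-generation Hoveyda–Grubbs catalyst, 10 mol %), 1,4-benzoquinone (20 mol %), toluene (1 mM), 80 °C, argon sparge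
Reagents that add atoms: none
Why: Ring-closing olefin metathesis: the catalyst first exchanges its benzylidene for the electron-richer monosubstituted olefin at C11, the C11 alkylidene then engages the C9 vinyl ketone in a ruthenacyclobutane, and its fragmentation creates C10=C11 while the ruthenium methylidene left behind re-enters the cycle and ethene escapes. The closest known reaction type is the metathesis macrocyclisation of an alkyl vinyl ketone onto a terminal alkene, which gives macrocyclic E-enones. The 14-membered carbocycle is closed end to end between the two CH2= termini, at 1 mM so that ring closure outruns oligomerisation and under an argon stream so that loss of ethene makes it irreversible. No stereocentre is created; the one new stereoelement, the 10E olefin, is set by the lower strain and full conjugation of the E-enone in a ring of this size. The step needs reaction at the two vinyl groups only, and the substrate secures this because C1=C2 is trisubstituted, electron-poor and shielded by the isopropyl group, so that the alternative five-ring closure from C11 onto C1 would have to pass through a ruthenacyclobutane at a fully substituted carbon. The medium is neutral, so C8 and C13 beside the ketones, the epoxide and the silyl ethers are untouched, and benzoquinone intercepts ruthenium hydrides that could move the C11 olefin.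

Step 20
Reactants: 36 macrocyclic (1E,10E)-dienedione bis-TBS ether
Product: 37 macrocyclic (1E)-enedione bis-TBS ether with saturated C10–C11
Conditions: [(Ph3P)CuH]6, toluene, degassed H2O, 0 °C → rt
Reagents that add atoms: none
Why: Conjugate reduction with Stryker's reagent: the bulky copper hydride adds to the α-unsubstituted, disubstituted C10=C11 enone much faster than to the α-isopropyl C1=C2 enone, and water protonates the C10 copper enolate before it can equilibrate toward C8 or add across the ring to C14.

Step 21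
Reactants: 37 macrocyclic (1E)-enedione bis-TBS ether
Product: 38 CNP0110598.2
Conditions: HF·pyridine, pyridine, THF, 0 °C → rt
Reagents that add atoms: none
Why: Buffered fluoride desilylation removes both TBS ethers, avoids the basic fluoride sources that would cause retro-aldol loss or β-elimination at C8 and epimerisation at C8/C13, and the excess pyridine protects the trisubstituted epoxide.

**Compound list**

1 | (R)-4-benzyl-1,3-oxazolidin-2-one | O=C1N[C@H](Cc2ccccc2)CO1 | starting material
2 | pent-4-enoyl chloride | C=CCCC(=O)Cl | starting material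
3 | (R)-4-benzyl-3-(pent-4-enoyl)-1,3-oxazolidin-2-one | C=CCCC(=O)N1[C@H](Cc2ccccc2)COC1=O | intermediate
4 | 1,3,5-trioxane | C1OCOCO1 | starting material
5 | trichlorotitanium (Z)-enolate of 3 | C=CC/C=C(\O[Ti](Cl)(Cl)Cl)N1[C@H](Cc2ccccc2)COC1=O | intermediate
6 | (R)-4-benzyl-3-[(S)-2-(hydroxymethyl)pent-4-enoyl]-1,3-oxazolidin-2-one | C=CC[C@@H](CO)C(=O)N1[C@H](Cc2ccccc2)COC1=O | intermediate
7 | (S)-2-(hydroxymethyl)-N-methoxy-N-methylpent-4-enamide | C=CC[C@@H](CO)C(=O)N(C)OC | intermediate
8 | (S)-2-[(tert-butyldimethylsilyloxy)methyl]-N-methoxy-N-methylpent-4-enamide | C=CC[C@@H](CO[Si](C)(C)C(C)(C)C)C(=O)N(C)OC | intermediate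
9 | but-2-yn-1-ol | CC#CCO | starting material
10 | sodium 2,2-bis(2-methoxyethoxy)-3-methyl-1-oxa-2-aluminacyclopent-3-en-2-uide (cyclic alkenylalanate) | [Na+].CC1=CCO[Al-]1(OCCOC)OCCOC | intermediate
11 | (Z)-3-iodobut-2-en-1-ol | C/C(I)=C/CO | intermediate
12 | B-alkyl-9-BBN adduct of 8 (boron on C5) | C(CC[C@@H](CO[Si](C)(C)C(C)(C)C)C(=O)N(C)OC)B1C2CCCC1CCC2 | intermediate
13 | (2S,6Z)-2-[(tert-butyldimethylsilyloxy)methyl]-8-hydroxy-N-methoxy-N,6-dimethyloct-6-enamide | OC/C=C(/C)CCC[C@@H](CO[Si](C)(C)C(C)(C)C)C(=O)N(C)OC | intermediate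
14 | (2S,6Z)-2-[(tert-butyldimethylsilyloxy)methyl]-8-hydroxy-6-methyloct-6-enal | OC/C=C(/C)CCC[C@@H](CO[Si](C)(C)C(C)(C)C)C=O | intermediate
15 | vinylmagnesium bromide | C=C[Mg]Br | starting material
16 | (2Z,7S)-7-[(tert-butyldimethylsilyloxy)methyl]-3-methyldeca-2,9-diene-1,8-diol, C9 epimers | OC/C=C(/C)CCC[C@@H](CO[Si](C)(C)C(C)(C)C)C(O)C=C | intermediate
17 | (4S)-4-[(tert-butyldimethylsilyloxy)methyl]-7-[(2R,3S)-3-(hydroxymethyl)-2-methyloxiran-2-yl]hept-1-en-3-ol, C9 epimers | OC[C@@H]1O[C@]1(C)CCC[C@@H](CO[Si](C)(C)C(C)(C)C)C(O)C=C | intermediate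
18 | (2R,3R)-3-{(4S)-4-[(tert-butyldimethylsilyloxy)methyl]-5-hydroxyhept-6-en-1-yl}-3-methyloxirane-2-carbaldehyde, C9 epimers | O=C[C@@H]1O[C@]1(C)CCC[C@@H](CO[Si](C)(C)C(C)(C)C)C(O)C=C | intermediate
19 | (2R,3R)-3-{(4S)-4-[(tert-butyldimethylsilyloxy)methyl]-5-(triethylsilyloxy)hept-6-en-1-yl}-3-methyloxirane-2-carbaldehyde, C9 epimers | O=C[C@@H]1O[C@]1(C)CCC[C@@H](CO[Si](C)(C)C(C)(C)C)C(O[Si](CC)(CC)CC)C=C | intermediate
20 | cis-but-2-ene | C/C=C\C | starting material
21 | ethyl glyoxylate | CCOC(=O)C=O | starting material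
22 | (Z)-crotylpotassium | C/C=C\C[K] | intermediate
23 | (Z)-crotyldiisopinocampheylborane, Ipc groups from (+)-α-pinene | C/C=C\CB([C@@H]1C[C@@H]2C[C@H]([C@H]1C)C2(C)C)[C@@H]1C[C@@H]2C[C@H]([C@H]1C)C2(C)C | intermediate
24 | diisopinocampheylborinate of 25 | C=C[C@@H](C)[C@H](OB([C@@H]1C[C@@H]2C[C@H]([C@H]1C)C2(C)C)[C@@H]1C[C@@H]2C[C@H]([C@H]1C)C2(C)C)C(=O)OCC | intermediate
25 | ethyl (2S,3R)-2-hydroxy-3-methylpent-4-enoate | C=C[C@@H](C)[C@H](O)C(=O)OCC | intermediate
26 | ethyl (2S,3R)-2-(tert-butyldimethylsilyloxy)-3-methylpent-4-enoate | C=C[C@@H](C)[C@H](O[Si](C)(C)C(C)(C)C)C(=O)OCC | intermediate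
27 | isobutylmagnesium bromide | CC(C)C[Mg]Br | starting material
28 | (2S,3R)-2-(tert-butyldimethylsilyloxy)-N-methoxy-N,3-dimethylpent-4-enamide | C=C[C@@H](C)[C@H](O[Si](C)(C)C(C)(C)C)C(=O)N(C)OC | intermediate
29 | (5S,6R)-5-(tert-butyldimethylsilyloxy)-2,6-dimethyloct-7-en-4-one | C=C[C@@H](C)[C@H](O[Si](C)(C)C(C)(C)C)C(=O)CC(C)C | intermediate
30 | di-n-butylboron (Z)-enolate of 29 (C14–O–B, C14=C1) | C=C[C@@H](C)[C@H](O[Si](C)(C)C(C)(C)C)/C(OB(CCCC)CCCC)=C/C(C)C | intermediate
31 | 1,2-syn aldol adduct of 29 and 19 (C2-OH), 3S,4R,8S,12R,13S | C=C[C@@H](C)[C@H](O[Si](C)(C)C(C)(C)C)C(=O)C(C(C)C)C(O)[C@@H]1O[C@]1(C)CCC[C@@H](CO[Si](C)(C)C(C)(C)C)C(O[Si](CC)(CC)CC)C=C | intermediate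
32 | C2 mesylate of 31 | C=C[C@@H](C)[C@H](O[Si](C)(C)C(C)(C)C)C(=O)C(C(C)C)C(OS(C)(=O)=O)[C@@H]1O[C@]1(C)CCC[C@@H](CO[Si](C)(C)C(C)(C)C)C(O[Si](CC)(CC)CC)C=C | intermediate
33 | seco (1E)-enone, C9 triethylsilyl ether, 3S,4R,8S,12R,13S | C=C[C@@H](C)[C@H](O[Si](C)(C)C(C)(C)C)C(=O)/C(C(C)C)=C/[C@@H]1O[C@]1(C)CCC[C@@H](CO[Si](C)(C)C(C)(C)C)C(O[Si](CC)(CC)CC)C=C | intermediate
34 | seco (1E)-enone, free C9 allylic alcohol | C=C[C@@H](C)[C@H](O[Si](C)(C)C(C)(C)C)C(=O)/C(C(C)C)=C/[C@@H]1O[C@]1(C)CCC[C@@H](CO[Si](C)(C)C(C)(C)C)C(O)C=C | intermediate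
35 | seco C9 vinyl ketone with C11 vinyl group, bis-TBS ether, 1E,3S,4R,8S,12R,13S | C=C[C@@H](C)[C@H](O[Si](C)(C)C(C)(C)C)C(=O)/C(C(C)C)=C/[C@@H]1O[C@]1(C)CCC[C@@H](CO[Si](C)(C)C(C)(C)C)C(=O)C=C | intermediate
36 | macrocyclic (1E,10E)-dienedione bis-TBS ether | CC(C)/C1=C\[C@@H]2O[C@]2(C)CCC[C@@H](CO[Si](C)(C)C(C)(C)C)C(=O)/C=C/[C@@H](C)[C@H](O[Si](C)(C)C(C)(C)C)C1=O | intermediate
37 | macrocyclic (1E)-enedione bis-TBS ether, C10–C11 saturated | CC(C)/C1=C\[C@@H]2O[C@]2(C)CCC[C@@H](CO[Si](C)(C)C(C)(C)C)C(=O)CC[C@@H](C)[C@H](O[Si](C)(C)C(C)(C)C)C1=O | intermediate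
38 | CNP0110598.2, (1E,3S,4R,8S,12R,13S)-3,4-epoxy-13-hydroxy-8-(hydroxymethyl)-1-isopropyl-4,12-dimethylcyclotetradec-1-ene-9,14-dione (ring numbering of the plan) | CC(C)/C1=C\[C@@H]2O[C@]2(C)CCC[C@@H](CO)C(=O)CC[C@@H](C)[C@H](O)C1=O | target

**Step count and risks**

Total steps: 21. Longest linear sequence: 17 steps (1–4, 6–11, 15–21), counted from 1 and 2.

Step 19. Intermolecular metathesis may overtake ring closure. Turnover may slow because the C14 carbonyl oxygen chelates the ruthenium alkylidene formed at C11. The catalyst may also decay at the electron-poor vinyl ketone. The fallback closes the same C10=C11 bond one oxidation level lower and sets out from 34. The free allylic hydroxyl group of 34 speeds up loading at the C10 vinyl group, and no electron-poor partner is involved. RuCl2(H2IMes)(PCy3)(=CHPh) (second-generation Grubbs catalyst) in dilute refluxing CH2Cl2 should give the macrocyclic (10E)-C9 allylic alcohol F1. Dess–Martin oxidation of F1 comes back to the route at 36.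

Step 20. Hydride may be delivered to C2 with opening of the adjacent epoxide. The C10 copper enolate may add across the ring to the C14 ketone, closing a five-membered ring. The enolate may also equilibrate toward C8, with loss of configuration or of the silyloxy group. The fallback avoids any nucleophilic metal enolate and sets out from 36. Et3SiH with catalytic RhCl(PPh3)3 in toluene should add in 1,4-fashion to the less hindered enone and hold the product as the C9 triethylsilyl enol ether F2. Buffered HF·pyridine then cleaves the enol ether and both TBS ethers of F2 in one operation and comes back at 38.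

Step 16. Olefin geometry may erode if the elimination is not stereoconvergent. DBU may deprotonate the γ-position (C3) of the product and open the epoxide. C13 may epimerise. The fallback replaces aldol addition and elimination by a carbonyl olefination and sets out from 26. Lithiated diethyl isobutylphosphonate (n-BuLi, THF, −78 °C) is acylated by the ester to give the α-isopropyl β-ketophosphonate F3. A Horner–Wadsworth–Emmons reaction of F3 with aldehyde 19 under Ba(OH)2 in wet THF forms C1=C2 directly, without a leaving group next to the epoxide, and comes back at 33. Olefin isomers would be separated at that stage.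

**Further compounds**

F1 | step 19 | macrocyclic (1E,10E)-C9 allylic alcohol, bis-TBS ether, C9 epimers | CC(C)/C1=C\[C@@H]2O[C@]2(C)CCC[C@@H](CO[Si](C)(C)C(C)(C)C)C(O)/C=C/[C@@H](C)[C@H](O[Si](C)(C)C(C)(C)C)C1=O
F2 | step 20 | macrocyclic C9 triethylsilyl enol ether (C9=C10), bis-TBS ether | CC(C)/C1=C\[C@@H]2O[C@]2(C)CCC[C@@H](CO[Si](C)(C)C(C)(C)C)C(O[Si](CC)(CC)CC)=CC[C@@H](C)[C@H](O[Si](C)(C)C(C)(C)C)C1=O
F3 | step 16 | diethyl [(5S,6R)-5-(tert-butyldimethylsilyloxy)-2,6-dimethyl-4-oxooct-7-en-3-yl]phosphonate | C=C[C@@H](C)[C@H](O[Si](C)(C)C(C)(C)C)C(=O)C(C(C)C)P(=O)(OCC)OCC
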